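**Retrosynthetic overview** (isochromene numbering: C1 = ring CH2, O2 = ring oxygen, C3 = aroyl-bearing carbon, C4 = vinylic CH, C4a/C8a = fusion carbons)
1. The target is taken back to its 1-(dimethylamino) derivative (C1 at the aldehyde oxidation level); ionic hydrogenation removes the amino group last.
2. This aminal is cut in one operation into 4,5-dimethoxybenzyne and the enaminone Me2N–CH=CH–CO–CO–Ar (Ar = 2,4-dimethoxyphenyl). The aryne inserts into the enaminone C=C bond ([2+2], 4π ring opening, oxa-6π ring closure), forming C4–C4a, C8a–C1 and C1–O2.
3. Enabling feature: the pyran ring O2–C3=C4–C4a=C8a–C1 is the closed valence isomer of a 1-oxatriene whose C3 carbonyl oxygen is already in place. The benzo ring, with methoxy groups at C6 and C7, is symmetrical about the C4a–C8a bond, so the aryne can give only one regioisomer.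
4. The enaminone comes from 1-(2,4-dimethoxyphenyl)propane-1,2-dione and DMF-DMA; the dione comes from Riley oxidation of 2',4'-dimethoxypropiophenone.
5. Ring order: both benzene rings are bought; a transient four-membered ring and then the pyran ring are formed in the key step.

Key step: step 3

Remark: the target is achiral. The benzocyclobutene and the aminal of the key step form as racemates (the benzocyclobutene as a diastereomer mixture); this is harmless because both stereocentres are lost before the target. 2',4'-Dimethoxypropiophenone and 4,5-dimethoxy-2-(trimethylsilyl)phenyl triflate are taken as purchasable.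

**Step 1**
Reactants: 1 1-(2,4-dimethoxyphenyl)propan-1-one
Product: 2 1-(2,4-dimethoxyphenyl)propane-1,2-dione
Conditions: SeO2, 1,4-dioxane/H2O, reflux
Reagents that add atoms: selenium dioxide O=[Se]=O
Why: Riley oxidation converts the enolisable CH2 next to the aryl ketone into a carbonyl, the standard way from propiophenones to 1-arylpropane-1,2-diones, and the methoxyarene tolerates it; no stereocentre is formed.

**Step 2**
Reactants: 2 1-(2,4-dimethoxyphenyl)propane-1,2-dione
Product: 3 (E)-4-(dimethylamino)-1-(2,4-dimethoxyphenyl)but-3-ene-1,2-dione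
Conditions: DMF-DMA, toluene, 90 °C
Reagents that add atoms: N,N-dimethylformamide dimethyl acetal COC(OC)N(C)C
Why: Enaminone formation by condensation of the amide acetal with the only enolisable position, the acetyl CH3 activated by the 1,2-dicarbonyl, should give the vinylogous amide as the less hindered E isomer; no stereocentre is formed.

**Step 3**
Reactants: 3 (E)-4-(dimethylamino)-1-(2,4-dimethoxyphenyl)but-3-ene-1,2-dione; 4 4,5-dimethoxy-2-(trimethylsilyl)phenyl trifluoromethanesulfonate
Product: 8 (2,4-dimethoxyphenyl)[1-(dimethylamino)-6,7-dimethoxy-1H-isochromen-3-yl]methanone, via 4,5-dimethoxybenzyne 5 (not isolated), via aminobenzocyclobutene 6 (not isolated), via ortho-quinodimethane 7 (not isolated)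
Conditions: CsF, MeCN, 25 then 50 °C, 4 added slowly to excess 3
Reagents that add atoms: none
Why: Proposed new method: fluoride strips the silyl group from 4 and triflate leaves to give the symmetrical aryne 5, the nucleophilic α-carbon of the vinylogous amide 3 adds to it and the aryl anion so formed collapses on the neighbouring iminium carbon (formal [2+2], four-membered ring closed 4-exo-trig), giving the donor–acceptor benzocyclobutene 6 with the new C4–C4a and C8a–C1 bonds. Because the bond between its two sp3 carbons carries the amino donor at one end and the acyl acceptor at the other, 6 should open near room temperature by conrotatory 4π ring opening to the ortho-quinodimethane 7, a 1-oxatriene (O2=C3–C4=C4a–C8a=C1) that closes the pyran ring by thermal disrotatory oxa-6π electrocyclisation, forming C1–O2 and restoring the benzene ring. The closest known reaction types are the [2+2] cycloaddition of arynes with enamides and vinylogous amides followed by opening to ortho-quinodimethides, and the thermal rearrangement of 1-acylbenzocyclobutenes to 1H-isochromenes; joining them on an enaminodione in one flask is the new element. The only new stereocentre, C1 of 8, is set without control (racemate) and disappears in step 4. The step needs carbon rather than oxygen attack of 3 on the aryne (the soft aryne matches the α-carbon, which carries the largest HOMO coefficient), capture of the aryl anion by the iminium carbon rather than by the C3 ketone (the iminium is the stronger electrophile at the same distance), and closure through the C3 carbonyl oxygen alone (the aroyl oxygen would have to form a seven-membered ring). Regiochemistry does not arise because 5 is symmetrical about the bond that becomes C4a–C8a.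

**Step 4**
Reactants: 8 (2,4-dimethoxyphenyl)[1-(dimethylamino)-6,7-dimethoxy-1H-isochromen-3-yl]methanone
Product: 10 (2,4-dimethoxyphenyl)(6,7-dimethoxy-1H-isochromen-3-yl)methanone, via 2-benzopyrylium trifluoroacetate 9 (not isolated)
Conditions: crude 8, Et3SiH, CF3CO2H, CH2Cl2, −20 to 0 °C
Reagents that add atoms: none
Why: Ionic hydrogenation of the N,O-acetal should work because protonation of the basic nitrogen expels dimethylamine to give the aromatic 2-benzopyrylium ion 9, which takes hydride from the silane at C1, the position whose reduction keeps the benzene ring and the acyl-conjugated enol ether intact, and the C1 stereocentre is erased.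

**Compound list**
1 | 1-(2,4-dimethoxyphenyl)propan-1-one (2',4'-dimethoxypropiophenone) | CCC(=O)c1ccc(OC)cc1OC | starting material
2 | 1-(2,4-dimethoxyphenyl)propane-1,2-dione | CC(=O)C(=O)c1ccc(OC)cc1OC | intermediate
3 | (E)-4-(dimethylamino)-1-(2,4-dimethoxyphenyl)but-3-ene-1,2-dione | CN(C)/C=C/C(=O)C(=O)c1ccc(OC)cc1OC | intermediate
4 | 4,5-dimethoxy-2-(trimethylsilyl)phenyl trifluoromethanesulfonate | COc1cc(OS(=O)(=O)C(F)(F)F)c([Si](C)(C)C)cc1OC | starting material
5 | 4,5-dimethoxybenzyne (1,2-didehydro-4,5-dimethoxybenzene) | COC1=CC#CC=C1OC | intermediate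
6 | 1-[8-(dimethylamino)-3,4-dimethoxybicyclo[4.2.0]octa-1,3,5-trien-7-yl]-2-(2,4-dimethoxyphenyl)ethane-1,2-dione (racemic, cis/trans mixture) | COc1ccc(C(=O)C(=O)C2C(N(C)C)c3cc(OC)c(OC)cc32)c(OC)c1 | intermediate
7 | 3-{6-[(dimethylamino)methylidene]-3,4-dimethoxycyclohexa-2,4-dien-1-ylidene}-1-(2,4-dimethoxyphenyl)propane-1,2-dione (amino group outward, acyl group inward) | COC1=C/C(=C\N(C)C)/C(=C\C(=O)C(=O)c2ccc(OC)cc2OC)C=C1OC | intermediate
8 | (2,4-dimethoxyphenyl)[1-(dimethylamino)-6,7-dimethoxy-1H-isochromen-3-yl]methanone (racemic) | COc1ccc(C(=O)C2=Cc3cc(OC)c(OC)cc3C(N(C)C)O2)c(OC)c1 | intermediate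
9 | 3-(2,4-dimethoxybenzoyl)-6,7-dimethoxy-2-benzopyrylium trifluoroacetate | COc1ccc(C(=O)c2cc3cc(OC)c(OC)cc3c[o+]2)c(OC)c1.[O-]C(=O)C(F)(F)F | intermediate
10 | (2,4-dimethoxyphenyl)(6,7-dimethoxy-1H-isochromen-3-yl)methanone | COc1ccc(C(=O)C2=Cc3cc(OC)c(OC)cc3CO2)c(OC)c1 | target

**Totals**
Total step count: 4. Longest linear sequence: 4 steps (1 → 2 → 3 → 8 → 10); 4 is a purchased partner.

**Steps most likely to fail**

Step 3 (carries the label). What may go wrong:
- attack of the vinylogous amide through oxygen instead of carbon;
- capture of the aryl anion by the C3 ketone or by a proton from the solvent instead of the iminium carbon;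
- interception of the ring-opened zwitterion by a second enaminone, by fluoride or by a second aryne before the pyran ring closes.

Fallback by known chemistry, from 2 to 10. Soft enolisation of 2 (Me3SiOTf, Et3N, CH2Cl2, 0 °C) should give 1-(2,4-dimethoxyphenyl)-2-[(trimethylsilyl)oxy]prop-2-en-1-one F1. Purchased 2-bromo-4,5-dimethoxybenzaldehyde is protected (HC(OMe)3, TsOH, MeOH) as 1-bromo-2-(dimethoxymethyl)-4,5-dimethoxybenzene F2. Palladium-catalysed α-arylation of the silyl enol ether (Pd(OAc)2, P(t-Bu)3, Bu3SnF, CsF, toluene, 85 °C) should join them at the terminal carbon to give 1-[2-(dimethoxymethyl)-4,5-dimethoxyphenyl]-3-(2,4-dimethoxyphenyl)propane-2,3-dione F3. Treatment with CF3CO2H and Et3SiH in CH2Cl2 should ionise the acetal and close the enol oxygen onto it to give (2,4-dimethoxyphenyl)(1,6,7-trimethoxy-1H-isochromen-3-yl)methanone F4, which is not isolated and is reduced through 9 to 10. This builds C4–C4a and C1–O2 in separate, precedented operations and needs no aryne.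

Step 4. What may go wrong:
- opening of the aminal by protonation at the ring oxygen, followed by hydride capture of the open iminium ion;
- over-reduction of the aryl ketone or of the enol ether double bond by the silane in acid.

Fallback, from 8 to 10. Acid-catalysed exchange of the amino group for a thiolate (PhSH, catalytic CF3CO2H, CH2Cl2) should give (2,4-dimethoxyphenyl)[6,7-dimethoxy-1-(phenylsulfanyl)-1H-isochromen-3-yl]methanone F5. Radical desulfurisation (Bu3SnH, AIBN, toluene, 100 °C) then replaces the hydride step with hydrogen-atom transfer to a benzylic α-oxy radical, which leaves the ketone and the enol ether untouched.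

Step 1. What may go wrong:
- incomplete oxidation, or oxidative cleavage of the C–C bond next to the new carbonyl;
- selenium residues carried into the amide acetal step.

Fallback, from 1 to 2. α-Nitrosation (isoamyl nitrite, HCl, Et2O) should give (E)-2-(hydroxyimino)-1-(2,4-dimethoxyphenyl)propan-1-one F6. Transoximation with aqueous formaldehyde and HCl then releases 2 without any selenium reagent.

**Further compounds**
F1 | step 3 | 1-(2,4-dimethoxyphenyl)-2-[(trimethylsilyl)oxy]prop-2-en-1-one | C=C(O[Si](C)(C)C)C(=O)c1ccc(OC)cc1OC
F2 | step 3 | 1-bromo-2-(dimethoxymethyl)-4,5-dimethoxybenzene | COC(OC)c1cc(OC)c(OC)cc1Br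
F3 | step 3 | 1-[2-(dimethoxymethyl)-4,5-dimethoxyphenyl]-3-(2,4-dimethoxyphenyl)propane-2,3-dione | COC(OC)c1cc(OC)c(OC)cc1CC(=O)C(=O)c1ccc(OC)cc1OC
F4 | step 3 | (2,4-dimethoxyphenyl)(1,6,7-trimethoxy-1H-isochromen-3-yl)methanone (racemic) | COc1ccc(C(=O)C2=Cc3cc(OC)c(OC)cc3C(OC)O2)c(OC)c1
F5 | step 4 | (2,4-dimethoxyphenyl)[6,7-dimethoxy-1-(phenylsulfanyl)-1H-isochromen-3-yl]methanone (racemic) | COc1ccc(C(=O)C2=Cc3cc(OC)c(OC)cc3C(Sc3ccccc3)O2)c(OC)c1
F6 | step 1 | (E)-2-(hydroxyimino)-1-(2,4-dimethoxyphenyl)propan-1-one | C/C(=N\O)C(=O)c1ccc(OC)cc1OC
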